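The methylene bridge is cut at both of its aryl–CH2 bonds, so the dimer falls into two copies of one bibenzyl and a one-carbon unit. The bridge carbon is bonded to ring B at the carbon between its OH and OMe oxygens and to ring A at the carbon between its OH and the ethylene chain. Each site can therefore carry lithium, by deprotonation between the two oxygens on ring B and by bromine–lithium exchange on ring A. In one flask carbon dioxide is joined to both aryllithiums, forming the two aryl–carbonyl bonds of a benzophenone. The precursors are the MOM ether of the O-benzyl bibenzyl phenol and its ortho-bromo congener.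

Key step: step 8

Remark: Ar = 4-(benzyloxy)-3-methoxyphenyl throughout; O-benzylvanillin, a catalogue benzyl ether of vanillin, is taken as starting material. The target has no stereocentre, and the stilbene of step 3 is carried as an E/Z mixture because its double bond is saturated in step 4.

Step 1
Reactants: 1 4-(benzyloxy)-3-methoxybenzaldehyde (O-benzylvanillin)
Product: 2 [4-(benzyloxy)-3-methoxyphenyl]methanol
Conditions: NaBH4, MeOH/THF, 0 °C
Reagents that add atoms: none
Why: Borohydride reduction of an aryl aldehyde should give the benzylic alcohol cleanly, the benzyl and methyl ethers being inert to hydride.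

Step 2
Reactants: 2 [4-(benzyloxy)-3-methoxyphenyl]methanol
Product: 3 [4-(benzyloxy)-3-methoxybenzyl]triphenylphosphonium bromide
Conditions: PPh3·HBr, MeCN, reflux
Reagents that add atoms: triphenylphosphine hydrobromide, [Br-].[PH+](c1ccccc1)(c1ccccc1)c1ccccc1
Why: Triphenylphosphine hydrobromide converts electron-rich benzylic alcohols directly into phosphonium bromides (acid-promoted SN1 substitution through the para-alkoxybenzyl cation, water being the only by-product), and the aryl benzyl ether should survive this weakly acidic salt.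

Step 3
Reactants: 3 [4-(benzyloxy)-3-methoxybenzyl]triphenylphosphonium bromide; 4 3-hydroxy-5-methoxybenzaldehyde
Product: 6 3-[2-(4-benzyloxy-3-methoxyphenyl)ethenyl]-5-methoxyphenol (E/Z mixture), via benzylidene phosphorane 5 (not isolated)
Conditions: KOt-Bu (2.3 equiv), THF, 0 °C → rt; 1 M HCl
Reagents that add atoms: none
Why: Wittig olefination with a semistabilised benzylidene ylide, in which one further equivalent of base holds the phenol of 4 as its phenoxide; this sits meta to the aldehyde and so should leave it electrophilic.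

Step 4
Reactants: 6 3-[2-(4-benzyloxy-3-methoxyphenyl)ethenyl]-5-methoxyphenol
Product: 7 3-[2-(4-benzyloxy-3-methoxyphenyl)ethyl]-5-methoxyphenol
Conditions: TsNHNH2, NaOAc, DME/H2O, reflux
Reagents that add atoms: none
Why: Diimide reduction (concerted syn transfer of H2 from HN=NH released by fragmentation of tosylhydrazide) should saturate both alkene isomers and cannot cleave the benzyl ether, which hydrogenation over palladium would endanger.

Step 5
Reactants: 7 3-[2-(4-benzyloxy-3-methoxyphenyl)ethyl]-5-methoxyphenol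
Product: 8 1-[2-(4-benzyloxy-3-methoxyphenyl)ethyl]-3-methoxy-5-(methoxymethoxy)benzene (ring B partner)
Conditions: MOMCl, i-Pr2NEt, CH2Cl2, 0 °C → rt
Reagents that add atoms: chloromethyl methyl ether, COCCl
Why: Williamson-type O-alkylation of the phenol installs the MOM acetal that later directs lithiation to the carbon between the two oxygens.

Step 6
Reactants: 7 3-[2-(4-benzyloxy-3-methoxyphenyl)ethyl]-5-methoxyphenol
Product: 9 2-bromo-3-[2-(4-benzyloxy-3-methoxyphenyl)ethyl]-5-methoxyphenol
Conditions: NBS (1.0 equiv), i-Pr2NH (10 mol%), CH2Cl2, –40 → 0 °C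
Reagents that add atoms: N-bromosuccinimide, O=C1CCC(=O)N1Br
Why: Amine-mediated ortho-bromination of a phenol with NBS delivers bromine through a hydrogen bond to the hydroxyl, so attack should fall ortho to OH and, of the two ortho carbons, at the one para to OMe (between OH and the ethylene chain); the resorcinol-type ring is far more nucleophilic than the catechol-type guaiacyl ring, which should stay untouched with one equivalent.

Step 7
Reactants: 9 2-bromo-3-[2-(4-benzyloxy-3-methoxyphenyl)ethyl]-5-methoxyphenol
Product: 10 2-bromo-1-[2-(4-benzyloxy-3-methoxyphenyl)ethyl]-5-methoxy-3-(methoxymethoxy)benzene (ring A partner)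
Conditions: MOMCl, i-Pr2NEt, CH2Cl2, 0 °C → rt
Reagents that add atoms: chloromethyl methyl ether, COCCl
Why: Williamson-type O-alkylation of the more acidic ortho-bromophenol gives the MOM ether, which tolerates the organolithium of the next step and chelates it.

Step 8
Reactants: 8 ring B MOM ether; 10 ring A aryl bromide; 11 carbon dioxide
Product: 16 {2-methoxy-6-(methoxymethoxy)-4-[2-(Ar)ethyl]phenyl}{4-methoxy-2-(methoxymethoxy)-6-[2-(Ar)ethyl]phenyl}methanone, via ring B aryllithium 12 (not isolated), via lithium carboxylate 13 (not isolated), via ring A aryllithium 14 (not isolated), via dilithium gem-diolate 15 (not isolated)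
Conditions: 8, n-BuLi (1.0 equiv), THF, 0 °C; CO2 (g), –78 °C, then evacuate/Ar at 0 °C; 10 (1.2 equiv), t-BuLi (2.4 equiv), THF, –78 °C, transferred by cannula, –78 °C → rt; H2O
Reagents that add atoms: carbon dioxide (compound 11), O=C=O
Why: n-BuLi deprotonates 8 at the carbon flanked by OMOM and OMe (directed ortho-metalation, both oxygens binding lithium) to give 12, which adds to carbon dioxide to give carboxylate 13; once excess gas is swept out, aryllithium 14, formed at the brominated carbon of 10 by bromine–lithium exchange, adds to the carboxylate carbon to give gem-diolate 15, which releases ketone 16 only on aqueous quench. The closest known reaction type is the one-pot synthesis of unsymmetrical ketones from an organolithium, carbon dioxide and a second organolithium, here applied to a tetra-ortho-substituted diaryl ketone. No ring is closed and no stereocentre is formed. The step needs site selectivity on each ring and mono-addition: the first is secured by the two flanking oxygens on ring B and by the position of bromine on ring A, the second by the dianionic gem-diolate, which cannot accept a further aryllithium. The ortho OMOM and OMe groups chelate lithium and should help the partners meet at the crowded carbon, and two equivalents of t-BuLi are used so that neither an alkyl bromide nor residual alkyllithium competes for 13.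

Step 9
Reactants: 16 bis-MOM benzophenone
Product: 17 {2-hydroxy-6-methoxy-4-[2-(Ar)ethyl]phenyl}{2-hydroxy-4-methoxy-6-[2-(Ar)ethyl]phenyl}methanone
Conditions: HCl (1.25 M in MeOH), THF, 40 °C
Reagents that add atoms: none
Why: Acid-catalysed transacetalisation should remove both MOM ethers while benzyl and methyl ethers persist; methanol traps the methoxymethyl cation as dimethoxymethane, so it cannot alkylate the arenes, which the ketone also deactivates.

Step 10
Reactants: 17 2,2'-dihydroxybenzophenone
Product: 18 2-({2-hydroxy-4-methoxy-6-[2-(Ar)ethyl]phenyl}methyl)-3-methoxy-5-[2-(Ar)ethyl]phenol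
Conditions: Et3SiH, TFA, CH2Cl2, 0 °C → rt
Reagents that add atoms: none
Why: Ionic hydrogenation should convert the protonated diaryl ketone into the benzhydrol by hydride transfer from the silane, after which ionisation to a cation stabilised by the ortho and para oxygens of both rings and a second hydride transfer give the methylene bridge; benzyl ethers tolerate dilute TFA at this temperature.

Step 11
Reactants: 18 bis-benzyl diarylmethane
Product: 19 2-({2-hydroxy-4-methoxy-6-[2-(4-hydroxy-3-methoxyphenyl)ethyl]phenyl}methyl)-5-[2-(4-hydroxy-3-methoxyphenyl)ethyl]-3-methoxyphenol (CNP0079001.0)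
Conditions: H2 (1 atm), 10% Pd/C, EtOAc/MeOH, rt
Reagents that add atoms: none
Why: Palladium-catalysed hydrogenolysis of the two aryl benzyl ethers under neutral conditions should leave the diarylmethane, the bibenzyl chains and the methyl ethers intact.

Compound list
1 | 4-(benzyloxy)-3-methoxybenzaldehyde (O-benzylvanillin) | COc1cc(C=O)ccc1OCc1ccccc1 | starting material
2 | [4-(benzyloxy)-3-methoxyphenyl]methanol | COc1cc(CO)ccc1OCc1ccccc1 | intermediate
3 | [4-(benzyloxy)-3-methoxybenzyl]triphenylphosphonium bromide | COc1cc(C[P+](c2ccccc2)(c2ccccc2)c2ccccc2)ccc1OCc1ccccc1.[Br-] | intermediate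
4 | 3-hydroxy-5-methoxybenzaldehyde | COc1cc(O)cc(C=O)c1 | starting material
5 | [4-(benzyloxy)-3-methoxybenzylidene]triphenylphosphorane | COc1cc(C=P(c2ccccc2)(c2ccccc2)c2ccccc2)ccc1OCc1ccccc1 | intermediate (not isolated)
6 | 3-[2-(4-benzyloxy-3-methoxyphenyl)ethenyl]-5-methoxyphenol, E/Z mixture | COc1cc(O)cc(C=Cc2ccc(OCc3ccccc3)c(OC)c2)c1 | intermediate
7 | 3-[2-(4-benzyloxy-3-methoxyphenyl)ethyl]-5-methoxyphenol | COc1cc(O)cc(CCc2ccc(OCc3ccccc3)c(OC)c2)c1 | intermediate
8 | 1-[2-(4-benzyloxy-3-methoxyphenyl)ethyl]-3-methoxy-5-(methoxymethoxy)benzene | COCOc1cc(CCc2ccc(OCc3ccccc3)c(OC)c2)cc(OC)c1 | intermediate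
9 | 2-bromo-3-[2-(4-benzyloxy-3-methoxyphenyl)ethyl]-5-methoxyphenol | COc1cc(O)c(Br)c(CCc2ccc(OCc3ccccc3)c(OC)c2)c1 | intermediate
10 | 2-bromo-1-[2-(4-benzyloxy-3-methoxyphenyl)ethyl]-5-methoxy-3-(methoxymethoxy)benzene | COCOc1cc(OC)cc(CCc2ccc(OCc3ccccc3)c(OC)c2)c1Br | intermediate
11 | carbon dioxide | O=C=O | starting material
12 | {2-methoxy-6-(methoxymethoxy)-4-[2-(Ar)ethyl]phenyl}lithium (ring B aryllithium) | [Li]c1c(OCOC)cc(CCc2ccc(OCc3ccccc3)c(OC)c2)cc1OC | intermediate (not isolated)
13 | lithium 2-methoxy-6-(methoxymethoxy)-4-[2-(Ar)ethyl]benzoate | [Li+].[O-]C(=O)c1c(OCOC)cc(CCc2ccc(OCc3ccccc3)c(OC)c2)cc1OC | intermediate (not isolated)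
14 | {4-methoxy-2-(methoxymethoxy)-6-[2-(Ar)ethyl]phenyl}lithium (ring A aryllithium) | [Li]c1c(OCOC)cc(OC)cc1CCc1ccc(OCc2ccccc2)c(OC)c1 | intermediate (not isolated)
15 | dilithium diarylmethanediolate (gem-diolate of ketone 16) | [Li+].[Li+].[O-]C([O-])(c1c(OCOC)cc(CCc2ccc(OCc3ccccc3)c(OC)c2)cc1OC)c1c(OCOC)cc(OC)cc1CCc1ccc(OCc2ccccc2)c(OC)c1 | intermediate (not isolated)
16 | {2-methoxy-6-(methoxymethoxy)-4-[2-(Ar)ethyl]phenyl}{4-methoxy-2-(methoxymethoxy)-6-[2-(Ar)ethyl]phenyl}methanone | COCOc1cc(CCc2ccc(OCc3ccccc3)c(OC)c2)cc(OC)c1C(=O)c1c(OCOC)cc(OC)cc1CCc1ccc(OCc2ccccc2)c(OC)c1 | intermediate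
17 | {2-hydroxy-6-methoxy-4-[2-(Ar)ethyl]phenyl}{2-hydroxy-4-methoxy-6-[2-(Ar)ethyl]phenyl}methanone | COc1cc(CCc2ccc(OCc3ccccc3)c(OC)c2)cc(O)c1C(=O)c1c(O)cc(OC)cc1CCc1ccc(OCc2ccccc2)c(OC)c1 | intermediate
18 | 2-({2-hydroxy-4-methoxy-6-[2-(Ar)ethyl]phenyl}methyl)-3-methoxy-5-[2-(Ar)ethyl]phenol | COc1cc(CCc2ccc(OCc3ccccc3)c(OC)c2)cc(O)c1Cc1c(O)cc(OC)cc1CCc1ccc(OCc2ccccc2)c(OC)c1 | intermediate
19 | 2-({2-hydroxy-4-methoxy-6-[2-(4-hydroxy-3-methoxyphenyl)ethyl]phenyl}methyl)-5-[2-(4-hydroxy-3-methoxyphenyl)ethyl]-3-methoxyphenol (CNP0079001.0) | COc1cc(O)c(Cc2c(O)cc(CCc3ccc(O)c(OC)c3)cc2OC)c(CCc2ccc(O)c(OC)c2)c1 | target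

Total step count: 11. Longest linear sequence: 10 steps (steps 1–4 and 6–11, from 1 to 19).

Steps most likely to fail

Step 8. The di-ortho-substituted aryllithium may add too slowly to the equally crowded carboxylate and be lost to proton abstraction on warming, which would return 8. It may also be intercepted by carbon dioxide that was not swept out. Fallback: the one-carbon unit is brought in at the aldehyde oxidation level in separate operations. Setting out from 8, aryllithium 12 (n-BuLi, THF, 0 °C) would be formylated with DMF to 2-methoxy-6-(methoxymethoxy)-4-[2-(Ar)ethyl]benzaldehyde F1. Aryllithium 14 (from 10, t-BuLi, –78 °C) should add to this less crowded and more electrophilic carbonyl to give the racemic diarylmethanol F2. Oxidation with Dess–Martin periodinane (NaHCO3, CH2Cl2) comes back to the route at 16.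

Step 6. Bromination may drift to the carbon para to the hydroxyl (between OMe and the chain) or run on to a dibromide, leaving a mixture of ring A regioisomers. Fallback: the two ring A oxygens are made identical so that both carbons ortho to the chain are equivalent, and the methyl group is placed after the union.
- Setting out from 3 and commercial 3,5-dihydroxybenzaldehyde, the aldehyde would be protected (MOMCl, i-Pr2NEt) as 3,5-bis(methoxymethoxy)benzaldehyde F3.
- Wittig reaction with ylide 5 should give the bis-MOM stilbene F4, and diimide reduction as in step 4 the bis-MOM bibenzyl F5.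
- NBS (MeCN, 0 °C) can then give only one ortho-to-chain monobromide, the bis-MOM aryl bromide F6.
- Under the conditions of step 8, the derived aryllithium F7 should add to carboxylate 13 to give the gem-diolate F8 and, after quench, the tris-MOM benzophenone F9.
- Methanolic HCl would give the 2,4,2'-trihydroxybenzophenone F10.
- MeI (1.05 equiv) with K2CO3 in acetone should methylate only the hydroxyl para to the carbonyl, the two ortho hydroxyls being hydrogen-bonded to it, and so come back to the route at 17.

Step 10. Hydride transfer to the hindered, doubly hydrogen-bonded carbonyl may stall, and long exposure to acid invites migration of benzyl groups onto the electron-rich rings. Fallback: the reduction is split into a nucleophilic hydride addition and a separate deoxygenation. Setting out from 17, LiAlH4 (THF, reflux) should give the racemic 2,2'-dihydroxybenzhydrol F11. This alcohol ionises far more easily than the ketone is protonated, and Et3SiH with BF3·OEt2 (CH2Cl2, –40 °C) should reduce it and come back to the route at 18.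

Further compounds
F1 | step 8 | 2-methoxy-6-(methoxymethoxy)-4-[2-(Ar)ethyl]benzaldehyde | COCOc1cc(CCc2ccc(OCc3ccccc3)c(OC)c2)cc(OC)c1C=O
F2 | step 8 | {2-methoxy-6-(methoxymethoxy)-4-[2-(Ar)ethyl]phenyl}{4-methoxy-2-(methoxymethoxy)-6-[2-(Ar)ethyl]phenyl}methanol, racemic | COCOc1cc(CCc2ccc(OCc3ccccc3)c(OC)c2)cc(OC)c1C(O)c1c(OCOC)cc(OC)cc1CCc1ccc(OCc2ccccc2)c(OC)c1
F3 | step 6 | 3,5-bis(methoxymethoxy)benzaldehyde | COCOc1cc(C=O)cc(OCOC)c1
F4 | step 6 | 1-[2-(4-benzyloxy-3-methoxyphenyl)ethenyl]-3,5-bis(methoxymethoxy)benzene, E/Z mixture | COCOc1cc(C=Cc2ccc(OCc3ccccc3)c(OC)c2)cc(OCOC)c1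
F5 | step 6 | 1-[2-(4-benzyloxy-3-methoxyphenyl)ethyl]-3,5-bis(methoxymethoxy)benzene | COCOc1cc(CCc2ccc(OCc3ccccc3)c(OC)c2)cc(OCOC)c1
F6 | step 6 | 2-bromo-1-[2-(4-benzyloxy-3-methoxyphenyl)ethyl]-3,5-bis(methoxymethoxy)benzene | COCOc1cc(OCOC)cc(CCc2ccc(OCc3ccccc3)c(OC)c2)c1Br
F7 | step 6 | {2,4-bis(methoxymethoxy)-6-[2-(Ar)ethyl]phenyl}lithium | [Li]c1c(OCOC)cc(OCOC)cc1CCc1ccc(OCc2ccccc2)c(OC)c1
F8 | step 6 | dilithium diarylmethanediolate (gem-diolate of F9) | [Li+].[Li+].[O-]C([O-])(c1c(OCOC)cc(CCc2ccc(OCc3ccccc3)c(OC)c2)cc1OC)c1c(OCOC)cc(OCOC)cc1CCc1ccc(OCc2ccccc2)c(OC)c1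
F9 | step 6 | {2-methoxy-6-(methoxymethoxy)-4-[2-(Ar)ethyl]phenyl}{2,4-bis(methoxymethoxy)-6-[2-(Ar)ethyl]phenyl}methanone | COCOc1cc(CCc2ccc(OCc3ccccc3)c(OC)c2)cc(OC)c1C(=O)c1c(OCOC)cc(OCOC)cc1CCc1ccc(OCc2ccccc2)c(OC)c1
F10 | step 6 | {2-hydroxy-6-methoxy-4-[2-(Ar)ethyl]phenyl}{2,4-dihydroxy-6-[2-(Ar)ethyl]phenyl}methanone | COc1cc(CCc2ccc(OCc3ccccc3)c(OC)c2)cc(O)c1C(=O)c1c(O)cc(O)cc1CCc1ccc(OCc2ccccc2)c(OC)c1
F11 | step 10 | 2-({2-hydroxy-4-methoxy-6-[2-(Ar)ethyl]phenyl}(hydroxy)methyl)-3-methoxy-5-[2-(Ar)ethyl]phenol, racemic | COc1cc(CCc2ccc(OCc3ccccc3)c(OC)c2)cc(O)c1C(O)c1c(O)cc(OC)cc1CCc1ccc(OCc2ccccc2)c(OC)c1
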